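## Structural features

The target 25 is a longipinane. Its core is a bicyclo[3.1.1]hept-2-en-1-one (a pinenone: C1 ketone, C2=C3 with the C3 methyl, bridgeheads C4 and C11, one-carbon bridges C5 and C10). The cyclobutane C4–C5–C11–C10 is spanned from C5 to C10 by the chain C6(Me2)–C7–C8–C9, which closes a seven-membered ring; these atom labels are used for all bicyclic intermediates. Each one-carbon bridge has an inner position (pointing at the other one-carbon bridge, away from C1–C3) and an outer position (lying over C1–C3). The seven-membered ring can only leave from the two inner positions, so C5–H and the C10 methyl are outer. Four contiguous stereocentres sit on the cyclobutane (4R,5S,10R,11R; C10 quaternary), and two neopentylic carbinol centres (7R,9R) are 1,3-trans across C8. Fragile groups are the angelate on O9 (Z to E drift to the tiglate), the senecioate on O7 (deconjugation through a vinylketene), any β-oxygenated C7 ketone (retro-aldol, elimination), and the cyclobutane, which does not tolerate a cationic or radical centre next to it for long. The real difficulties are the inner–inner relationship of C6 and C9, the absolute configuration of a core whose two halves (C4, C11) differ only by the sense of the enone, and the distinction of two similar hindered hydroxyls. The key step uses the 1,3-dioxygen pattern C7/C9 across C8: with C6 and C10 quaternary, a C7 methyl ketone can enolise only towards C8 and a C9 aldehyde not at all, and both are held 1,3-cis on the cyclobutane.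

## Logic of the disconnections

25 ⇒ 23 + 24, and 23 ⇒ 20 + 21. The two ester C–O bonds (O7–acyl, O9–acyl) are cut first, because both acyl groups isomerise easily and should see no further chemistry. This leaves a diol and two commercial acyl donors. The forward steps must tell two neopentylic hydroxyls apart (O9 first) and must not touch the Z alkene of the first ester.

20 ⇒ 19. The C7–H bond is cut, which turns the 1,3-trans diol into a β-hydroxy ketone. The C9 hydroxyl can then deliver hydride to C7 from its own face, so C7 follows from C9. The gain is one stereocentre less and the aldol retron C7(=O)–C8–C9(OH). The demand is that hydride comes only from boron bound to O9 and that the enone stays.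

19 ⇒ 16. The C8–C9 bond is cut, opening the seven-membered ring to a methyl ketone and an aldehyde on the intact pinenone. It is the only aldol pair the carbons allow. The gain is one ring, one bond and one stereocentre. The demand is that the reagent chooses the aldehyde face, and that the ketone is enolised in the presence of the aldehyde and the enone.

16 ⇒ 15 ⇒ 14 ⇒ 13. The C9 aldehyde is masked as a chiral acetal, the C1 oxygen is taken back to an allylic CH2, and the ring alkene is moved to the exocyclic position. The aldehyde and the enone would not survive the carbanion chemistry of the side chain, and the exocyclic alkene is what the cycloaddition delivers. The demand is a late allylic oxidation that picks C1 and an acetal cleavage that does not start the aldol.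

13 ⇒ 11 ⇒ 9 ⇒ 8 ⇒ 7. The side chain on C5 is dismantled: C7–C8, the two C6–CH3 bonds, C5–H and C5=C6, back to a C5 ketone. C5 is made by adding hydrogen to an sp2 carbon that already carries C6: the inner face of C5 is covered by the C10 substituent, so whatever arrives at C5 arrives outer. For the same reason the reverse order is not used. Attaching C6 to C5 by radical or nucleophilic opening of a C5–C10 bicyclobutane would put the new carbon outer, and the seven-membered ring could then not be closed. The demand is clean outer-face hydride delivery and two alkylations next to a hindered centre.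

7 ⇒ 6 ⇒ 4. C4–C10 and C5–C11 are cut together in a ketene–alkene [2+2] retron. This removes the cyclobutane and the three remaining ring stereocentres at once and leaves an open-chain dienoic acid; the alkene geometry fixes C10 relative to C4 and C11. The demand is the crossed (bridged) regiochemistry and a handle for the absolute configuration, which the chiral acetal provides by making the two antipodal cores separable.

4 ⇒ 3 ⇒ 2 ⇒ 1. Ester hydrolysis, acetalisation and allylic oxidation of the E methyl group lead back to a commercial monoterpene ester. It already holds ten of the fifteen core carbons and the E-trisubstituted alkene. The demand is oxidation at the distal alkene only, with E selectivity.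

## Other disconnections considered

Alternative 1: The cut is C5–C6, made on a monocyclic cyclobutene; the enone ring (C1–C2) is built afterwards. Forward, a TiCl4-promoted Mukaiyama–Michael addition of the tetrasubstituted C6=C7 silyl enol ether in the C10 side chain to C5 of a cyclobut-1-ene-1-carboxylate would give the bicyclo[4.1.1]octanone ester A1 (ketone at C7 of the target, position 3 of the bicycle).
- In favour: C6 is delivered from a chain anchored on C10, so the inner position at C5 is enforced by the tether. C9 is set beforehand by an ordinary asymmetric carbonyl addition, and its PMB ether already distinguishes O9 from O7. On these points (C5 control, C9 control, hydroxyl differentiation) it is better than the chosen plan.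
- Against: the bond joins a fully substituted enol ether carbon to a cyclobutene carbon in a seven-membered closure, on an acid-sensitive strained ester. C11 is set only by protonation of the ester enolate. The six-membered enone still has to be annulated from the C11 ester and the C4 isopropenyl group.
- Comparison: structurally it secures the ring junction more surely. Mechanistically the chosen aldol (methyl ketone onto an aldehyde) is the easier bond. In step economy the two are about equal up to the key step, but the chosen plan needs three steps after it, against an annulation plus redox adjustments.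

Alternative 2: The cut is C4–C10, so the cyclobutane is closed last. Forward, anodic oxidation of a cis-fused six–seven bicycle with a C9 methyl enol ether and a C1 silyl dienol ether would couple C10 with C4 across the ring and give the silyl ether A2.
- In favour: the precursor is a strain-free bicycle open to standard annulation. C1 and C9 appear as carbonyls in the same step. The strained ring is not carried through a long sequence, which is better than the chosen plan (it carries the cyclobutane from step 4). O7 is already protected, so the two oxygens are differentiated from the start, which is also better.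
- Against: enol ether radical-cation couplings are reliable for five- and six-membered rings. A four-membered closure that also creates the quaternary C10 has to compete with solvent capture and with plain oxidation of the dienol ether to a dienone. C9 must afterwards be reduced to 9R next to C10; a hydroxyl-directed reduction from O7 would mirror step 13 and is equal to the chosen plan.
- Comparison: equal or shorter in count and simpler in protecting-group logic, but far less secure in mechanism.

Alternative 3: The cuts are C5–C6 and C9–C10 together. Forward, the tertiary α-keto radical from a bromo ynone (Ir(ppy)3, Hantzsch ester, visible light) would add to bridgehead C5 of a tricyclic bicyclobutane enone, and the C10 radical would close 7-endo on the alkyne to give the dienedione A3.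
- In favour: two bonds and the seven-membered ring in one operation from small pieces. This is clearly the best step economy, better than the chosen plan, and the C8=C9 enone is a handle for O9.
- Against: homolytic attack on a bicyclobutane bridgehead is expected at the rear lobe of the central bond, from the side of the three-carbon bridge. C6 would then take the outer position at C5 and the bridgehead hydrogen the inner one, the opposite of what 25 needs, and an outer chain cannot be reached by the C10 radical. The same reasoning excludes making 16 by radical addition and carbonylation across this bond. The bicyclobutane is chiral only through its bridgehead methyl and would need its own asymmetric synthesis.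
- Comparison: shorter on paper but at odds with the shape of the cage. The chosen plan uses the same facial bias in the productive sense (step 6).

Key step: step 12

Assumption: the facial preference of Ipc2BCl-derived methyl ketone enolates in open-chain additions ((+)-reagent to the Si face, (−)-reagent to the Re face of the aldehyde) is recalled from precedent and taken to hold in the ring closure; both antipodes are commercial, so the choice can be reversed.

## Route

Step 1
Reactants: 1 methyl (2E)-3,7-dimethylocta-2,6-dienoate (methyl geranate)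
Product: 2 methyl (2E,6E)-3,7-dimethyl-8-oxoocta-2,6-dienoate
Conditions: SeO2 (1.5 equiv), 1,4-dioxane, 80 °C
Reagents that add atoms: selenium dioxide, O=[Se]=O
Why: Riley allylic oxidation (ene reaction, [2,3]-shift, further oxidation of the allylic alcohol to the enal); the electron-rich C6=C7 alkene should react before the conjugated one, and the methyl trans to the chain is attacked, which gives the E enal.

Step 2
Reactants: 2 methyl (2E,6E)-3,7-dimethyl-8-oxoocta-2,6-dienoate
Product: 3 methyl (2E,6E)-7-[(4R,5R)-4,5-dimethyl-1,3-dioxolan-2-yl]-3-methylocta-2,6-dienoate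
Conditions: (2R,3R)-butane-2,3-diol (2 equiv), PPTS (cat.), benzene, reflux, Dean–Stark
Reagents that add atoms: (2R,3R)-butane-2,3-diol, C[C@@H](O)[C@H](O)C
Why: Acid-catalysed acetalisation with azeotropic removal of water; the C2-symmetric diol adds no stereocentre at the acetal carbon, keeps C9 at the aldehyde oxidation level through the carbanion steps, and makes the two antipodal cores of step 4 diastereomers.

Step 3
Reactants: 3 methyl (2E,6E)-7-[(4R,5R)-4,5-dimethyl-1,3-dioxolan-2-yl]-3-methylocta-2,6-dienoate
Product: 4 (2E,6E)-7-[(4R,5R)-4,5-dimethyl-1,3-dioxolan-2-yl]-3-methylocta-2,6-dienoic acid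
Conditions: LiOH·H2O, THF/MeOH/H2O, rt; then 1 M HCl to pH 4, 0 °C
Reagents that add atoms: lithium hydroxide, [Li+].[OH-]
Why: Saponification of the methyl ester; the acetal is stable to base and the acidification is brief and cold.

Step 4
Reactants: 4 (2E,6E)-7-[(4R,5R)-4,5-dimethyl-1,3-dioxolan-2-yl]-3-methylocta-2,6-dienoic acid
Product: 7 (1R,5S,7S)-7-[(4R,5R)-4,5-dimethyl-1,3-dioxolan-2-yl]-7-methyl-2-methylidenebicyclo[3.1.1]heptan-6-one, via acid chloride 5 (not isolated), via vinylketene 6 (not isolated)
Conditions: 1-chloro-N,N,2-trimethylprop-1-en-1-amine, CH2Cl2, 0 °C to rt; then slow addition to Et3N, toluene, 110 °C (0.005 M)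
Reagents that add atoms: none
Why: Neutral formation of the acid chloride, dehydrochlorination through the C3 methyl to the vinylketene, and thermal intramolecular [2+2] ketene–alkene cycloaddition; the ketene carbonyl carbon should bond to the less substituted alkene carbon (C11) and the ketene α-carbon (C4) to C10, which gives the bridged bicyclo[3.1.1]heptan-6-one and sets C4, C10 and C11. The addition is suprafacial on the alkene, so the E geometry places the methyl outer and the dioxolanyl group inner on C10. Both core antipodes should form; they are diastereomers through the (4R,5R)-acetal and are to be separated by chromatography, 7 being the isomer with the core of 25.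

Step 5
Reactants: 7 (1R,5S,7S)-7-[(4R,5R)-4,5-dimethyl-1,3-dioxolan-2-yl]-7-methyl-2-methylidenebicyclo[3.1.1]heptan-6-one
Product: 8 2-{7-[(4R,5R)-4,5-dimethyl-1,3-dioxolan-2-yl]-7-methyl-2-methylidenebicyclo[3.1.1]heptan-6-ylidene}acetonitrile (E/Z mixture; ring centres as in 7)
Conditions: (EtO)2P(O)CH2CN, NaH, THF, 0 to 65 °C
Reagents that add atoms: diethyl (cyanomethyl)phosphonate, N#CCP(=O)(OCC)OCC
Why: Horner–Wadsworth–Emmons olefination; the ketone cannot enolise (both α-carbons are bridgeheads), ring strain favours addition of the small phosphonate anion from the outer face, and collapse to the alkene is expected to be faster than fragmentation of the strained alkoxide. The alkene geometry is of no consequence.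

Step 6
Reactants: 8 2-{7-[(4R,5R)-4,5-dimethyl-1,3-dioxolan-2-yl]-7-methyl-2-methylidenebicyclo[3.1.1]heptan-6-ylidene}acetonitrile
Product: 9 2-{7-[(4R,5R)-4,5-dimethyl-1,3-dioxolan-2-yl]-7-methyl-2-methylidenebicyclo[3.1.1]heptan-6-yl}acetonitrile (cyanomethyl inner, cis to the dioxolanyl group; C5–H outer; other centres as in 7)
Conditions: Cu(OAc)2·H2O (5 mol %), 1,2-bis(diphenylphosphino)benzene (5 mol %), (EtO)2MeSiH, t-BuOH, toluene, rt
Reagents that add atoms: none
Why: Copper hydride conjugate reduction (hydrocupration of the unsaturated nitrile, protonation by t-BuOH); the inner face of C5 is covered by the dioxolanyl group on C10, so hydride should arrive from the outer face and push the cyanomethyl group inner, as in the hydrogenation of β-pinene to cis-pinane. The isolated methylidene is not reduced.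

Step 7
Reactants: 9 2-{7-[(4R,5R)-4,5-dimethyl-1,3-dioxolan-2-yl]-7-methyl-2-methylidenebicyclo[3.1.1]heptan-6-yl}acetonitrile
Product: 11 2-{7-[(4R,5R)-4,5-dimethyl-1,3-dioxolan-2-yl]-7-methyl-2-methylidenebicyclo[3.1.1]heptan-6-yl}-2-methylpropanenitrile (ring centres as in 9), via monomethyl nitrile 10 (not isolated)
Conditions: LiN(iPr)2, THF/DMPU, −78 °C, then MeI; second cycle in the same flask, −78 to 0 °C
Reagents that add atoms: iodomethane, CI
Why: Two deprotonation–methylation cycles of the nitrile (SN2 on iodomethane); the small linear nitrile anion is the established way to a quaternary carbon next to a hindered centre. C5 has no acidic hydrogen, so its configuration is kept.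

Step 8
Reactants: 11 2-{7-[(4R,5R)-4,5-dimethyl-1,3-dioxolan-2-yl]-7-methyl-2-methylidenebicyclo[3.1.1]heptan-6-yl}-2-methylpropanenitrile
Product: 13 3-{7-[(4R,5R)-4,5-dimethyl-1,3-dioxolan-2-yl]-7-methyl-2-methylidenebicyclo[3.1.1]heptan-6-yl}-3-methylbutan-2-one (ring centres as in 9), via ketimine 12 (not isolated)
Conditions: MeLi, Et2O, 0 °C to rt; then aq. AcOH, rt
Reagents that add atoms: methyllithium, [Li]C; water, O
Why: Addition of methyllithium to the tertiary nitrile stops at the N-lithio ketimine (no α-hydrogen, no second addition); mild acid hydrolysis should give the methyl ketone and leave the dioxolane intact.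

Step 9
Reactants: 13 3-{7-[(4R,5R)-4,5-dimethyl-1,3-dioxolan-2-yl]-7-methyl-2-methylidenebicyclo[3.1.1]heptan-6-yl}-3-methylbutan-2-one
Product: 14 3-{7-[(4R,5R)-4,5-dimethyl-1,3-dioxolan-2-yl]-2,7-dimethylbicyclo[3.1.1]hept-2-en-6-yl}-3-methylbutan-2-one (ring centres as in 13)
Conditions: RuHCl(CO)(PPh3)3 (5 mol %), toluene, 80 °C
Reagents that add atoms: none
Why: Ruthenium hydride insertion and β-hydride elimination move the exocyclic alkene into the ring to the more stable trisubstituted C2=C3 alkene (β-pinene to α-pinene type); no cation or radical is formed next to the cyclobutane, and the bridgehead C4 stops further migration.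

Step 10
Reactants: 14 3-{7-[(4R,5R)-4,5-dimethyl-1,3-dioxolan-2-yl]-2,7-dimethylbicyclo[3.1.1]hept-2-en-6-yl}-3-methylbutan-2-one
Product: 15 3-{(1R,5R,6R,7S)-6-[(4R,5R)-4,5-dimethyl-1,3-dioxolan-2-yl]-2,6-dimethyl-4-oxobicyclo[3.1.1]hept-2-en-7-yl}-3-methylbutan-2-one
Conditions: CrO3, 3,5-dimethylpyrazole, CH2Cl2, −20 °C
Reagents that add atoms: chromium trioxide, O=[Cr](=O)=O
Why: Allylic oxidation with the CrO3–3,5-dimethylpyrazole complex should convert the ring methylene C1, the only secondary allylic position, into the enone carbonyl (α-pinene to verbenone type); the ketone and the hindered acetal are expected to survive at low temperature.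

Step 11
Reactants: 15 3-{(1R,5R,6R,7S)-6-[(4R,5R)-4,5-dimethyl-1,3-dioxolan-2-yl]-2,6-dimethyl-4-oxobicyclo[3.1.1]hept-2-en-7-yl}-3-methylbutan-2-one
Product: 16 (1R,5R,6R,7S)-2,6-dimethyl-7-(2-methyl-3-oxobutan-2-yl)-4-oxobicyclo[3.1.1]hept-2-ene-6-carbaldehyde (4R,5S,10R,11R in the labels of 25)
Conditions: TFA/H2O (4:1), CH2Cl2, 0 °C
Reagents that add atoms: water, O
Why: Acid hydrolysis of the dioxolane releases the neopentyl aldehyde and the chiral diol; short exposure at 0 °C is meant to keep an acid-catalysed aldol of 16 from setting in.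

Step 12
Reactants: 16 (1R,5R,6R,7S)-2,6-dimethyl-7-(2-methyl-3-oxobutan-2-yl)-4-oxobicyclo[3.1.1]hept-2-ene-6-carbaldehyde
Product: 19 (4R,5S,9R,10R,11R)-9-hydroxylongipin-2-ene-1,7-dione, via boron enolate 17 (not isolated), via boron aldolate 18 (not isolated)
Conditions: (−)-Ipc2BCl (1.5 equiv), Et3N (2 equiv), Et2O, −78 to −20 °C; then pH 7 buffer, MeOH, 30% H2O2, 0 °C
Reagents that add atoms: none
Why: Ipc2BCl and Et3N convert the C7 methyl ketone into the boron enolate 17 (C8 is its only enolisable position); boron then binds the C9 aldehyde and C8 adds through a closed, boat-like six-membered boron transition state to the aldolate 18, which is cleaved oxidatively to 19. The closest known reaction type is the Ipc2BCl-mediated aldol addition of a methyl ketone to an aldehyde, here in intramolecular form. The seven-membered ring (C5–C6–C7–C8–C9–C10–C11) closes in the 7-(enolendo)-exo-trig mode: the enolate C7=C8 lies inside the new ring and the aldehyde oxygen outside. The one new stereocentre, C9, is controlled by the reagent: the two aldehyde faces differ only by the remote sense of the enone, so the isopinocampheyl groups are relied on to send C8 to the Re face (9R), and the 9-epimer is to be removed by chromatography. The step needs enolisation of the saturated ketone in preference to γ-deprotonation of the enone through the C3 methyl and to hydride transfer from the reagent to the aldehyde; the more basic unconjugated carbonyl, the neopentyl hindrance of the aldehyde, the amine and the low temperature are expected to secure this. The 1,3-cis hold of C6 and C9 on the cyclobutane keeps C8 within reach of C9, so ring closure should outrun intermolecular aldol, and no other enolate can form because C6 and C10 are quaternary and C11 is a bridgehead.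

Step 13
Reactants: 19 (4R,5S,9R,10R,11R)-9-hydroxylongipin-2-ene-1,7-dione
Product: 20 (4R,5S,7R,9R,10R,11R)-7,9-dihydroxylongipin-2-en-1-one
Conditions: Me4NBH(OAc)3, MeCN/AcOH (1:1), −25 °C
Reagents that add atoms: none
Why: Evans–Saksena reduction; the C9 hydroxyl exchanges an acetate on boron and delivers hydride intramolecularly to the C7 ketone from its own face, which should give the 1,3-trans (7R,9R) diol. Triacetoxyborohydride does not reduce the enone.

Step 14
Reactants: 20 (4R,5S,7R,9R,10R,11R)-7,9-dihydroxylongipin-2-en-1-one; 21 (2Z)-2-methylbut-2-enoic acid (angelic acid)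
Product: 23 (4R,5S,7R,9R,10R,11R)-7-hydroxy-1-oxolongipin-2-en-9-yl (2Z)-2-methylbut-2-enoate, via mixed anhydride 22 (not isolated)
Conditions: 21, 2,4,6-trichlorobenzoyl chloride, Et3N, toluene, rt; then 20 (1.2 equiv of anhydride), 75 °C
Reagents that add atoms: none
Why: Yamaguchi-type esterification through the mixed anhydride, run without DMAP so that the Z double bond is kept; the C9 hydroxyl, next to the tied-back cyclobutane carbon C10, is expected to be acylated before the C7 hydroxyl, which is flanked by the gem-dimethyl carbon C6.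

Step 15
Reactants: 23 (4R,5S,7R,9R,10R,11R)-7-hydroxy-1-oxolongipin-2-en-9-yl (2Z)-2-methylbut-2-enoate; 24 3-methylbut-2-enoyl chloride
Product: 25 (4R,5S,7R,9R,10R,11R)-7-(3-methylbut-2-enoyloxy)-1-oxolongipin-2-en-9-yl (2Z)-2-methylbut-2-enoate
Conditions: pyridine, CH2Cl2, 0 to 40 °C
Reagents that add atoms: none
Why: Acylation of the remaining hindered C7 hydroxyl by the acid chloride with pyridine as base and acyl-transfer catalyst; pyridine is too weak to deconjugate the senecioyl unit through its vinylketene or to isomerise the angelate.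

## Compound list

1 | methyl (2E)-3,7-dimethylocta-2,6-dienoate (methyl geranate) | COC(=O)/C=C(\C)CCC=C(C)C | starting material
2 | methyl (2E,6E)-3,7-dimethyl-8-oxoocta-2,6-dienoate | COC(=O)/C=C(\C)CC/C=C(\C)C=O | intermediate
3 | methyl (2E,6E)-7-[(4R,5R)-4,5-dimethyl-1,3-dioxolan-2-yl]-3-methylocta-2,6-dienoate | COC(=O)/C=C(\C)CC/C=C(\C)C1O[C@H](C)[C@@H](C)O1 | intermediate
4 | (2E,6E)-7-[(4R,5R)-4,5-dimethyl-1,3-dioxolan-2-yl]-3-methylocta-2,6-dienoic acid | OC(=O)/C=C(\C)CC/C=C(\C)C1O[C@H](C)[C@@H](C)O1 | intermediate
5 | (2E,6E)-7-[(4R,5R)-4,5-dimethyl-1,3-dioxolan-2-yl]-3-methylocta-2,6-dienoyl chloride | ClC(=O)/C=C(\C)CC/C=C(\C)C1O[C@H](C)[C@@H](C)O1 | intermediate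
6 | (6E)-7-[(4R,5R)-4,5-dimethyl-1,3-dioxolan-2-yl]-3-methylideneocta-1,6-dien-1-one (vinylketene) | O=C=CC(=C)CC/C=C(\C)C1O[C@H](C)[C@@H](C)O1 | intermediate
7 | (1R,5S,7S)-7-[(4R,5R)-4,5-dimethyl-1,3-dioxolan-2-yl]-7-methyl-2-methylidenebicyclo[3.1.1]heptan-6-one | O=C1[C@H]2CCC(=C)[C@@H]1[C@]2(C3O[C@H](C)[C@@H](C)O3)C | intermediate
8 | 2-{7-[(4R,5R)-4,5-dimethyl-1,3-dioxolan-2-yl]-7-methyl-2-methylidenebicyclo[3.1.1]heptan-6-ylidene}acetonitrile (E/Z mixture; ring centres as in 7) | N#CC=C1[C@H]2CCC(=C)[C@@H]1[C@]2(C3O[C@H](C)[C@@H](C)O3)C | intermediate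
9 | 2-{7-[(4R,5R)-4,5-dimethyl-1,3-dioxolan-2-yl]-7-methyl-2-methylidenebicyclo[3.1.1]heptan-6-yl}acetonitrile (cyanomethyl cis to the dioxolanyl group) | N#CC[C@@H]1[C@H]2CCC(=C)[C@@H]1[C@]2(C3O[C@H](C)[C@@H](C)O3)C | intermediate
10 | 2-{7-[(4R,5R)-4,5-dimethyl-1,3-dioxolan-2-yl]-7-methyl-2-methylidenebicyclo[3.1.1]heptan-6-yl}propanenitrile (both epimers at the nitrile α-carbon) | N#CC(C)[C@@H]1[C@H]2CCC(=C)[C@@H]1[C@]2(C3O[C@H](C)[C@@H](C)O3)C | intermediate
11 | 2-{7-[(4R,5R)-4,5-dimethyl-1,3-dioxolan-2-yl]-7-methyl-2-methylidenebicyclo[3.1.1]heptan-6-yl}-2-methylpropanenitrile | N#CC(C)(C)[C@@H]1[C@H]2CCC(=C)[C@@H]1[C@]2(C3O[C@H](C)[C@@H](C)O3)C | intermediate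
12 | 3-{7-[(4R,5R)-4,5-dimethyl-1,3-dioxolan-2-yl]-7-methyl-2-methylidenebicyclo[3.1.1]heptan-6-yl}-3-methylbutan-2-imine | CC(=N)C(C)(C)[C@@H]1[C@H]2CCC(=C)[C@@H]1[C@]2(C3O[C@H](C)[C@@H](C)O3)C | intermediate
13 | 3-{7-[(4R,5R)-4,5-dimethyl-1,3-dioxolan-2-yl]-7-methyl-2-methylidenebicyclo[3.1.1]heptan-6-yl}-3-methylbutan-2-one | CC(=O)C(C)(C)[C@@H]1[C@H]2CCC(=C)[C@@H]1[C@]2(C3O[C@H](C)[C@@H](C)O3)C | intermediate
14 | 3-{7-[(4R,5R)-4,5-dimethyl-1,3-dioxolan-2-yl]-2,7-dimethylbicyclo[3.1.1]hept-2-en-6-yl}-3-methylbutan-2-one | CC(=O)C(C)(C)[C@@H]1[C@H]2CC=C(C)[C@@H]1[C@]2(C3O[C@H](C)[C@@H](C)O3)C | intermediate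
15 | 3-{(1R,5R,6R,7S)-6-[(4R,5R)-4,5-dimethyl-1,3-dioxolan-2-yl]-2,6-dimethyl-4-oxobicyclo[3.1.1]hept-2-en-7-yl}-3-methylbutan-2-one | CC(=O)C(C)(C)[C@@H]1[C@H]2C(=O)C=C(C)[C@@H]1[C@]2(C3O[C@H](C)[C@@H](C)O3)C | intermediate
16 | (1R,5R,6R,7S)-2,6-dimethyl-7-(2-methyl-3-oxobutan-2-yl)-4-oxobicyclo[3.1.1]hept-2-ene-6-carbaldehyde | CC(=O)C(C)(C)[C@@H]1[C@H]2C(=O)C=C(C)[C@@H]1[C@]2(C=O)C | intermediate
17 | bis[(1R,2S,3R,5R)-isopinocampheyl]boron enolate of 16 (O–B on C7, C7=C8) | C=C(OB([C@@H]3C[C@@H]4C[C@@H](C4(C)C)[C@H]3C)[C@@H]5C[C@@H]6C[C@@H](C6(C)C)[C@H]5C)C(C)(C)[C@@H]1[C@H]2C(=O)C=C(C)[C@@H]1[C@]2(C=O)C | intermediate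
18 | bis[(1R,2S,3R,5R)-isopinocampheyl]boron 9-aldolate of 19 | B([C@@H]1C[C@@H]2C[C@@H](C2(C)C)[C@H]1C)([C@@H]1C[C@@H]2C[C@@H](C2(C)C)[C@H]1C)O[C@@H]3CC(=O)C(C)(C)[C@@H]4[C@H]5C(=O)C=C(C)[C@@H]4[C@]53C | intermediate
19 | (4R,5S,9R,10R,11R)-9-hydroxylongipin-2-ene-1,7-dione | O[C@@H]1CC(=O)C(C)(C)[C@@H]2[C@H]3C(=O)C=C(C)[C@@H]2[C@]31C | intermediate
20 | (4R,5S,7R,9R,10R,11R)-7,9-dihydroxylongipin-2-en-1-one | O[C@@H]1C[C@@H](O)C(C)(C)[C@@H]2[C@H]3C(=O)C=C(C)[C@@H]2[C@]31C | intermediate
21 | (2Z)-2-methylbut-2-enoic acid (angelic acid) | C/C=C(/C)C(=O)O | starting material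
22 | (2Z)-2-methylbut-2-enoic 2,4,6-trichlorobenzoic anhydride | C/C=C(/C)C(=O)OC(=O)c1c(Cl)cc(Cl)cc1Cl | intermediate
23 | (4R,5S,7R,9R,10R,11R)-7-hydroxy-1-oxolongipin-2-en-9-yl (2Z)-2-methylbut-2-enoate | C/C=C(/C)C(=O)O[C@@H]1C[C@@H](O)C(C)(C)[C@@H]2[C@H]3C(=O)C=C(C)[C@@H]2[C@]31C | intermediate
24 | 3-methylbut-2-enoyl chloride | CC(C)=CC(=O)Cl | starting material
25 | (4R,5S,7R,9R,10R,11R)-7-(3-methylbut-2-enoyloxy)-1-oxolongipin-2-en-9-yl (2Z)-2-methylbut-2-enoate | C/C=C(/C)C(=O)O[C@@H]1C[C@@H](OC(=O)C=C(C)C)C(C)(C)[C@@H]2[C@H]3C(=O)C=C(C)[C@@H]2[C@]31C | target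

## Step count and least certain steps

Total step count: 15. Longest linear sequence: 15 steps (1 to 25).

Step 12 (key step). Most likely to go wrong is the facial selectivity at C9: the ring closure has a different transition-state geometry from the open-chain additions on which the choice of antipode rests, and the bias of Ipc2B methyl ketone enolates is moderate. Hydride transfer from the reagent to the aldehyde may also compete with enolisation. Fallback, setting out from 16 and returning to 19:
- Close the ring without reagent control with (c-C6H11)2BCl and Et3N to the mixture of 19 and its 9-epimer (4R,5S,9S,10R,11R)-9-hydroxylongipin-2-ene-1,7-dione F1.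
- Convert the mixture with MsCl and Et3N into the 9-mesylates F2 and eliminate with DBU to longipina-2,8-diene-1,7-dione F3 (the compound called A3 above).
- Conjugate borylation (CuCl, NaOt-Bu, the Josiphos antipode that delivers boron to the Re face of C9, B2pin2, MeOH) should take the disubstituted C8=C9 enone before the β,β-disubstituted ring enone and give the 9R pinacol boronate F4.
- NaBO3·4H2O oxidises C–B to C–OH with retention, which gives 19.

Step 4. Most likely to go wrong is oligomerisation of the vinylketene, because the acetal makes the C10=C11 alkene a poor nucleophile; separation of the two core diastereomers is the second concern and can be moved to 9, 11 or 13. Fallback, setting out from 4 and returning to 7: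
- Make the N,N-dimethylamide F5 (from 5 and Me2NH).
- Activate it with Tf2O and 2,4,6-collidine in 1,2-dichloroethane to the more electrophilic vinyl keteniminium ion, whose intramolecular [2+2] gives the cyclobutaniminium triflate F6.
- Hydrolyse with aqueous NaHCO3 to 7 and its diastereomer.

Step 6. Most likely to go wrong is insufficient face selectivity, or no reaction, in the hydrocupration, since both faces of C5 are flanked. Fallback, setting out from 7 and returning to 13 (it replaces steps 5 to 8):
- Add the tetrasubstituted lithium enolate of 3-methylbutan-2-one (from 3-methyl-2-(trimethylsilyloxy)but-2-ene and MeLi) to the strained ketone at −78 °C to give the tertiary aldol F7.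
- Trap the lithium aldolate in the same flask with methyl chlorooxoacetate as the methyl oxalate F8.
- Reduce with Bu3SnH and AIBN in toluene at 110 °C; the planar C5 radical should take hydrogen on the open outer face whatever the configuration of F7, which gives 13.

Step 10. Most likely to go wrong is competing oxidation at the acetal C–H or at the C3 methyl. Fallback, setting out from 11 and returning to 15 (it replaces steps 8 to 10 by a carbonyl transposition):
- Ozonolysis (O3, then Me2S) of the methylidene gives the C3 ketone F9.
- Saegusa–Ito dehydrogenation (LiN(iPr)2, Me3SiCl; Pd(OAc)2) gives the C1=C2 enone F10.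
- Excess MeLi adds 1,2 to the enone and once to the nitrile; aqueous AcOH then gives the tertiary allylic alcohol methyl ketone F11.
- Pyridinium chlorochromate, [C5H5NH][CrO3Cl], effects the oxidative 1,3-transposition to 15.

Step 14. Most likely to go wrong is poor discrimination between the two neopentylic hydroxyls. Fallback, setting out from 19 and returning to 25 (it replaces steps 13 to 15 and differentiates the oxygens by mechanism):
- Evans–Tishchenko reduction (SmI2 0.3 equiv, CH3CHO, THF, −10 °C) gives the 1,3-trans 9-acetate 7-alcohol F12.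
- Acylation with 24, pyridine and catalytic DMAP gives the 9-acetate 7-senecioate F13.
- K2CO3 in MeOH at 0 °C removes the acetate before the conjugated ester and gives the 9-alcohol 7-senecioate F14.
- The mixed anhydride 22 in toluene at 75 °C then gives 25.

## Further compounds

F1 | step 12 | (4R,5S,9S,10R,11R)-9-hydroxylongipin-2-ene-1,7-dione | O[C@H]1CC(=O)C(C)(C)[C@@H]2[C@H]3C(=O)C=C(C)[C@@H]2[C@]31C
F2 | step 12 | (4R,5S,10R,11R)-1,7-dioxolongipin-2-en-9-yl methanesulfonate (both C9 epimers) | CS(=O)(=O)OC1CC(=O)C(C)(C)[C@@H]2[C@H]3C(=O)C=C(C)[C@@H]2[C@]31C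
F3 | step 12 | (4R,5S,10R,11R)-longipina-2,8-diene-1,7-dione | C1=CC(=O)C(C)(C)[C@@H]2[C@H]3C(=O)C=C(C)[C@@H]2[C@]31C
F4 | step 12 | (4R,5S,9R,10R,11R)-9-(4,4,5,5-tetramethyl-1,3,2-dioxaborolan-2-yl)longipin-2-ene-1,7-dione | CC1(C)OB(OC1(C)C)[C@@H]2CC(=O)C(C)(C)[C@@H]3[C@H]4C(=O)C=C(C)[C@@H]3[C@]42C
F5 | step 4 | (2E,6E)-7-[(4R,5R)-4,5-dimethyl-1,3-dioxolan-2-yl]-N,N,3-trimethylocta-2,6-dienamide | CN(C)C(=O)/C=C(\C)CC/C=C(\C)C1O[C@H](C)[C@@H](C)O1
F6 | step 4 | N-{7-[(4R,5R)-4,5-dimethyl-1,3-dioxolan-2-yl]-7-methyl-2-methylidenebicyclo[3.1.1]heptan-6-ylidene}-N-methylmethanaminium trifluoromethanesulfonate (ring centres as in 7) | C[N+](C)=C1[C@H]2CCC(=C)[C@@H]1[C@]2(C3O[C@H](C)[C@@H](C)O3)C.[O-]S(=O)(=O)C(F)(F)F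
F7 | step 6 | 3-{7-[(4R,5R)-4,5-dimethyl-1,3-dioxolan-2-yl]-6-hydroxy-7-methyl-2-methylidenebicyclo[3.1.1]heptan-6-yl}-3-methylbutan-2-one (hydroxyl inner, side chain outer) | CC(=O)C(C)(C)[C@@]1(O)[C@H]2CCC(=C)[C@@H]1[C@]2(C3O[C@H](C)[C@@H](C)O3)C
F8 | step 6 | methyl oxalate of F7 | CC(=O)C(C)(C)[C@@]1(OC(=O)C(=O)OC)[C@H]2CCC(=C)[C@@H]1[C@]2(C3O[C@H](C)[C@@H](C)O3)C
F9 | step 10 | 2-{7-[(4R,5R)-4,5-dimethyl-1,3-dioxolan-2-yl]-7-methyl-2-oxobicyclo[3.1.1]heptan-6-yl}-2-methylpropanenitrile (ring centres as in 11) | N#CC(C)(C)[C@@H]1[C@H]2CCC(=O)[C@@H]1[C@]2(C3O[C@H](C)[C@@H](C)O3)C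
F10 | step 10 | 2-{7-[(4R,5R)-4,5-dimethyl-1,3-dioxolan-2-yl]-7-methyl-2-oxobicyclo[3.1.1]hept-3-en-6-yl}-2-methylpropanenitrile | N#CC(C)(C)[C@@H]1[C@H]2C=CC(=O)[C@@H]1[C@]2(C3O[C@H](C)[C@@H](C)O3)C
F11 | step 10 | 3-{7-[(4R,5R)-4,5-dimethyl-1,3-dioxolan-2-yl]-2-hydroxy-2,7-dimethylbicyclo[3.1.1]hept-3-en-6-yl}-3-methylbutan-2-one (both carbinol epimers) | CC(=O)C(C)(C)[C@@H]1[C@H]2C=CC(C)(O)[C@@H]1[C@]2(C3O[C@H](C)[C@@H](C)O3)C
F12 | step 14 | (4R,5S,7R,9R,10R,11R)-7-hydroxy-1-oxolongipin-2-en-9-yl acetate | CC(=O)O[C@@H]1C[C@@H](O)C(C)(C)[C@@H]2[C@H]3C(=O)C=C(C)[C@@H]2[C@]31C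
F13 | step 14 | (4R,5S,7R,9R,10R,11R)-9-acetoxy-1-oxolongipin-2-en-7-yl 3-methylbut-2-enoate | CC(=O)O[C@@H]1C[C@@H](OC(=O)C=C(C)C)C(C)(C)[C@@H]2[C@H]3C(=O)C=C(C)[C@@H]2[C@]31C
F14 | step 14 | (4R,5S,7R,9R,10R,11R)-9-hydroxy-1-oxolongipin-2-en-7-yl 3-methylbut-2-enoate | O[C@@H]1C[C@@H](OC(=O)C=C(C)C)C(C)(C)[C@@H]2[C@H]3C(=O)C=C(C)[C@@H]2[C@]31C
A1 | alternative 1 | methyl bicyclo[4.1.1]octan-3-one-7-carboxylate with 2-(4-methoxybenzyloxy), 1,4,4-trimethyl and 8-isopropenyl groups (C7 ketone, C9 OPMB, C11 ester, C4 isopropenyl in the labels of 25) | COc1ccc(cc1)CO[C@@H]1CC(=O)C(C)(C)[C@@H]2[C@@H](C(=O)OC)[C@@]1(C)[C@H]2C(C)=C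
A2 | alternative 2 | (4R,5S,7R,10R,11R)-7-(tert-butyldimethylsilyloxy)longipin-2-ene-1,9-dione | O=C1C[C@@H](O[Si](C)(C)C(C)(C)C)C(C)(C)[C@@H]2[C@H]3C(=O)C=C(C)[C@@H]2[C@]31C
A3 | alternative 3 | (4R,5S,10R,11R)-longipina-2,8-diene-1,7-dione | C1=CC(=O)C(C)(C)[C@@H]2[C@H]3C(=O)C=C(C)[C@@H]2[C@]31C
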